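**Assumptions.** Geranyl bromide, (2E,6E)-farnesyl bromide and prenol are bought as the pure isomers named. Triterpenoid numbering is used for the ring: C3 = carbinol, C4 = CMe2, C5 = CH bearing the chain, C10 = C–Me, C1 = ring =CH, C2 = CH2. Common reagents are not numbered; those that leave atoms in a product are given with SMILES in each step.

## Retrosynthetic overview

1. Camelliol C ⇐ acyclic (S)-epoxy allylic sulfone 14 by a proposed Ti(III) radical epoxide opening / 6-endo cyclization / β-sulfonyl fragmentation. The single ring is formed in the last step; this step makes C4–C5, sets C5 and fixes the alkene at C1=C10.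
2. 14 ⇐ C25 allylic sulfone 10 + (S)-epoxy triflate 13 by α-alkylation of the sulfone anion (C1–C2 bond). The C3 stereocenter comes from Sharpless epoxidation of prenol.
3. 10 ⇐ C25 allylic alcohol 8 ⇐ sulfone coupling of TBS-protected 8-hydroxygeranyl phenyl sulfone 4 with farnesyl bromide 5, then Pd/hydride desulfonylation (tail-to-tail C11–C12 bond).
4. 4 ⇐ geranyl bromide 1 by sulfinate displacement and E-selective SeO2 allylic oxidation.

## Route

**Step 1**
Reactants: 1, geranyl bromide
Product: 2, geranyl phenyl sulfone
Conditions: PhSO2Na, DMF, rt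
Reagents that add atoms: sodium benzenesulfinate, [Na+].[O-]S(=O)c1ccccc1
Why: SN2 S-alkylation of sulfinate by a primary allylic bromide, which keeps the 2E alkene.

**Step 2**
Reactants: 2, geranyl phenyl sulfone
Product: 3, (2E,6E)-2,6-dimethyl-8-(phenylsulfonyl)octa-2,6-dien-1-ol
Conditions: SeO2 (cat.), t-BuOOH, salicylic acid (cat.), CH2Cl2, 0 °C to rt; then NaBH4, MeOH, 0 °C
Reagents that add atoms: selenium dioxide, O=[Se]=O (delivers O); tert-butyl hydroperoxide, CC(C)(C)OO (reoxidant)
Why: Sharpless SeO2 allylic oxidation (ene / [2,3] shift) hydroxylates the E-methyl of the electron-rich terminal alkene only, since the 2,3-alkene is deactivated by the sulfone; NaBH4 returns over-oxidized enal to the alcohol.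

**Step 3**
Reactants: 3
Product: 4, TBS ether of 3
Conditions: TBSCl, imidazole, DMF, rt
Reagents that add atoms: tert-butyldimethylsilyl chloride, CC(C)(C)[Si](C)(C)Cl
Why: Standard silylation of a primary alcohol, so that only the sulfone α-CH2 is deprotonated in step 4.

**Step 4**
Reactants: 4; 5, (2E,6E)-farnesyl bromide
Product: 6, TBS ether of (2E,6E,10E,14E)-2,6,11,15,19-pentamethyl-8-(phenylsulfonyl)icosa-2,6,10,14,18-pentaen-1-ol (racemic at C8)
Conditions: n-BuLi, THF, −78 °C; then 5, −78 to −20 °C
Reagents that add atoms: none (new atoms come from reactant 5)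
Why: Biellmann-type α-alkylation of a lithiated allylic sulfone with an allylic bromide forms the tail-to-tail 1,5-diene junction with both alkene geometries untouched.

**Step 5**
Reactants: 6
Product: 7, TBS ether of (2E,6E,10E,14E)-2,6,11,15,19-pentamethylicosa-2,6,10,14,18-pentaen-1-ol
Conditions: PdCl2(dppp) (5 mol %), LiEt3BH, THF, 0 °C
Reagents that add atoms: none
Why: Pd-catalysed reductive desulfonylation via a π-allyl, with hydride delivered to the less substituted terminus, so the E-trisubstituted alkene stays in place; the silyl ether is inert.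

**Step 6**
Reactants: 7
Product: 8, (2E,6E,10E,14E)-2,6,11,15,19-pentamethylicosa-2,6,10,14,18-pentaen-1-ol
Conditions: TBAF, THF, 0 °C to rt
Reagents that add atoms: none
Why: Fluoride cleavage of the Si–O bond, harmless to the polyene.

**Step 7**
Reactants: 8
Product: 9, (2E,6E,10E,14E)-1-bromo-2,6,11,15,19-pentamethylicosa-2,6,10,14,18-pentaene
Conditions: MsCl, Et3N, THF, −40 °C; then LiBr, 0 °C (used directly)
Reagents that add atoms: lithium bromide, [Li+].[Br-]
Why: Low-temperature SN2 displacement of the primary allylic mesylate by bromide, without allylic transposition or E/Z loss.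

**Step 8**
Reactants: 9
Product: 10, [(2E,6E,10E,14E)-2,6,11,15,19-pentamethylicosa-2,6,10,14,18-pentaen-1-yl]sulfonylbenzene
Conditions: PhSO2Na, DMF, 0 °C to rt
Reagents that add atoms: sodium benzenesulfinate, [Na+].[O-]S(=O)c1ccccc1
Why: SN2 S-alkylation of sulfinate at the primary allylic carbon places the sulfone on the future C1 with the C10=C5 alkene E.

**Step 9**
Reactants: 11, prenol (3-methylbut-2-en-1-ol)
Product: 12, (S)-(3,3-dimethyloxiran-2-yl)methanol
Conditions: Ti(OiPr)4 (5 mol %), L-(+)-DIPT (7 mol %), t-BuOOH, 4 Å MS, CH2Cl2, −20 °C; non-aqueous workup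
Reagents that add atoms: tert-butyl hydroperoxide, CC(C)(C)OO
Why: Sharpless asymmetric epoxidation; L-(+)-tartrate delivers oxygen to the same face as in geraniol → (2S,3S)-epoxygeraniol, giving the (S)-epoxy alcohol (typically about 90–95% ee), and this sets C3 of the target.

**Step 10**
Reactants: 12
Product: 13, (S)-(3,3-dimethyloxiran-2-yl)methyl trifluoromethanesulfonate
Conditions: Tf2O, 2,6-di-tert-butyl-4-methylpyridine, CH2Cl2, −78 °C (cold solution used at once)
Reagents that add atoms: triflic anhydride, O=S(=O)(OS(=O)(=O)C(F)(F)F)C(F)(F)F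
Why: O-triflation of the primary alcohol with a hindered base does not touch the stereocenter and gives an electrophile reactive enough for SN2 at −78 °C.

**Step 11**
Reactants: 10; 13
Product: 14, (2S)-3,3-dimethyl-2-[(3E,7E,11E,15E)-3,7,12,16,20-pentamethyl-2-(phenylsulfonyl)henicosa-3,7,11,15,19-pentaen-1-yl]oxirane, i.e. 1-(phenylsulfonyl)-(3S)-2,3-oxidosqualene, about 1:1 epimers at the sulfone carbon
Conditions: 10, n-BuLi (1.0 equiv), THF, −78 °C; then 13, −78 °C; NH4Cl quench
Reagents that add atoms: none (new atoms come from reactant 13)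
Why: α-selective alkylation of the lithiated allylic sulfone by SN2 at the primary triflate, which outpaces opening of the hindered trisubstituted epoxide; the epoxide stereocenter is untouched, and the mixed sulfone-carbon configuration does not matter because that carbon becomes sp2.

**Step 12**
Reactants: 14
Product: 15, camelliol C, (1S,3R)-2,2,4-trimethyl-3-[(3E,7E,11E)-3,8,12,16-tetramethylheptadeca-3,7,11,15-tetraenyl]cyclohex-4-en-1-ol
Conditions: Cp2TiCl2 (20 mol %), Mn dust, 2,4,6-collidine·HCl, degassed THF (0.01 M), rt, slow addition of 14; aqueous workup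
Reagents that add atoms: none
Why: Proposed new method: Cp2Ti(III)Cl opens the epoxide by C4–O homolysis to a nucleophilic β-titanoxy tertiary radical, which adds 6-endo to C5 (the γ-carbon of the allylic sulfone) through a chair transition state with C3–OTi and the E-alkene chain both pseudo-equatorial, giving the 3,5-cis ring with C3 (S) retained and C5 (R) new; the resulting C10 tertiary radical is β to the sulfonyl group and expels PhSO2•, which should be faster than a second 6-endo closure onto the next alkene, so the cascade stops at the monocycle with the alkene fixed at C1=C10, and PhSO2• is reduced by Ti(III) to sulfinate before it can isomerize alkenes; the closest known reaction types are titanocene(III)-mediated epoxypolyene radical cyclization (which normally terminates as the exocyclic alkene) and radical addition–fragmentation (SH2′ allyl transfer) of allyl sulfones.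

## Compound list

1 | geranyl bromide | CC(C)=CCC/C(C)=C/CBr | starting material
2 | geranyl phenyl sulfone | CC(C)=CCC/C(C)=C/CS(=O)(=O)c1ccccc1 | intermediate
3 | (2E,6E)-2,6-dimethyl-8-(phenylsulfonyl)octa-2,6-dien-1-ol | OC/C(C)=C/CC/C(C)=C/CS(=O)(=O)c1ccccc1 | intermediate
4 | TBS ether of 3 | CC(C)(C)[Si](C)(C)OC/C(C)=C/CC/C(C)=C/CS(=O)(=O)c1ccccc1 | intermediate
5 | (2E,6E)-farnesyl bromide | CC(C)=CCC/C(C)=C/CC/C(C)=C/CBr | starting material
6 | C25 8-sulfonyl TBS ether (racemic at C8) | CC(C)(C)[Si](C)(C)OC/C(C)=C/CC/C(C)=C/C(C/C=C(\C)CC/C=C(\C)CCC=C(C)C)S(=O)(=O)c1ccccc1 | intermediate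
7 | C25 pentaenyl TBS ether | CC(C)(C)[Si](C)(C)OC/C(C)=C/CC/C(C)=C/CC/C=C(\C)CC/C=C(\C)CCC=C(C)C | intermediate
8 | (2E,6E,10E,14E)-2,6,11,15,19-pentamethylicosa-2,6,10,14,18-pentaen-1-ol | OC/C(C)=C/CC/C(C)=C/CC/C=C(\C)CC/C=C(\C)CCC=C(C)C | intermediate
9 | C25 allylic bromide | BrC/C(C)=C/CC/C(C)=C/CC/C=C(\C)CC/C=C(\C)CCC=C(C)C | intermediate
10 | C25 allylic phenyl sulfone | O=S(=O)(C/C(C)=C/CC/C(C)=C/CC/C=C(\C)CC/C=C(\C)CCC=C(C)C)c1ccccc1 | intermediate
11 | prenol | CC(C)=CCO | starting material
12 | (S)-(3,3-dimethyloxiran-2-yl)methanol | OC[C@@H]1OC1(C)C | intermediate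
13 | (S)-(3,3-dimethyloxiran-2-yl)methyl triflate | O=S(=O)(OC[C@@H]1OC1(C)C)C(F)(F)F | intermediate
14 | 1-(phenylsulfonyl)-(3S)-2,3-oxidosqualene (epimers at the sulfone carbon) | CC(C)=CCC/C(C)=C/CC/C(C)=C/CC/C=C(\C)CC/C=C(\C)C(C[C@@H]1OC1(C)C)S(=O)(=O)c1ccccc1 | intermediate
15 | camelliol C | CC(C)=CCC/C(C)=C/CC/C(C)=C/CC/C=C(\C)CC[C@@H]1C(C)=CC[C@H](O)C1(C)C | target

## Summary

Total steps: 12. Longest linear sequence: 10 (steps 1–8, 11, 12 from geranyl bromide); steps 9–10 are the side branch.

Steps most likely to fail, with fallbacks: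

1. **Step 12 (proposed new cyclization/fragmentation).** Risks are Ti-mediated deoxygenation of the epoxide before cyclization, modest cis/trans selectivity at C5, and sulfonyl-radical side reactions such as 1,3-sulfonyl shift. Fallback (known chemistry, ring first): Lewis-acid (ZrCl4 or MeAlCl2) epoxy-olefin cyclization of (S)-6,7-epoxygeranyl acetate to the 3-hydroxy-α-cyclogeranyl acetate, separated from the γ-isomer. Then TBS protection, conversion of the CH2OAc arm to the α-cyclogeranyl phenyl sulfone, alkylation of its anion with the C20 allylic bromide (the prenyl-derived lower homologue of 9, made as in steps 1–7), Na(Hg) desulfonylation and TBAF.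
2. **Step 11 (alkylation with the epoxy triflate).** Risks are triflate decomposition and competing epoxide opening. Fallback: alkylate 10 with the acetonide-protected diol electrophile 4-(iodomethyl)-2,2,5,5-tetramethyl-1,3-dioxolane, made by Sharpless dihydroxylation of a prenyl ester and chosen to give the (3R)-diol. After coupling, hydrolyse the acetonide, mesylate the secondary OH and close with K2CO3/MeOH, which inverts C3 to the (S)-epoxide 14.
3. **Step 2 (SeO2 allylic oxidation).** Risks are low conversion and over-oxidation. Fallback: build the E-2-methylallyl alcohol terminus by olefination instead. Epoxidize the terminal alkene of 2 with mCPBA, cleave with HIO4 to the aldehyde, run an E-selective Wittig reaction with Ph3P=C(Me)CO2Et, and reduce with DIBAL to 3.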